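**Retrosynthetic overview**

1. The 14-membered carbocycle is opened at the bond between the tertiary carbinol carbon C8 (C(OH)CH3, next to the tetrahydrofuran ring) and the ring CH2 C7. In the forward sense an alkynylmagnesium at C7 adds to a 2-acetyltetrahydrofuran ketone; the C6≡C7 alkyne stands for CH2CH2 and a C5 carbinol for the ring ketone.
2. The feature that makes this possible: the tetrahydrofuran ring oxygen sits on C9, the carbon next to the C8 carbonyl. This α-alkoxy ketone forms a five-membered chelate (carbonyl O–Mg–ring O) that activates the ketone and fixes the face of attack.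
3. The seco-precursor comes from a double ozonolysis (vinyl → C5 aldehyde on the lactone C–O carbon, isopropenyl → C8 acetyl), then Zn-mediated addition of trimethylsilylacetylene to the aldehyde.
4. Both halves derive from (R)-linalool. Fragment B is a tetrahydrofuran β-keto ester and fragment A an enal; an organocatalytic Michael addition joins them and sets the lactone CH stereocentre C1. The ε-lactone is then closed on the linalool tertiary alcohol.
5. Ring order: tetrahydrofuran (step 1) → seven-membered lactone (step 12) → 14-membered carbocycle (step 18). Exocyclic methylene, C5 ketone and acetate are adjusted last.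

Key step: step 18

Remark on locants (cembrane-type numbering): C1 = lactone-ring CH; C4 = lactone C–O carbon (methyl-bearing); C5 = ring ketone carbon; C6, C7 = ring CH2CH2; C8 = tertiary carbinol; C9 = tetrahydrofuran CH; C12 = tetrahydrofuran quaternary carbon; C13 = acetoxy carbon.

Assumption: the C5 carbinol centre made in step 16 is carried as a mixture of epimers (21–25, 28) and is erased by oxidation in step 21. The β-keto ester carbon of 12 and the lactone α-carbon of 26 and 27 are likewise undefined and later become CH2 or trigonal.

**Route**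

Step 1
Reactants: 1 (R)-linalool
Product: 3 (2R,5R)-trans-linalool oxide (furanoid), via (3R,6S)-6,7-epoxylinalool 2 (not isolated)
Conditions: ent-Shi ketone (L-fructose-derived, 0.3 equiv), Oxone, K2CO3, Bu4NHSO4, MeCN–dimethoxymethane–aq. buffer (pH 10.5), 0 °C; then CSA (cat.), CH2Cl2, 0 °C
Reagents that add atoms: Oxone (potassium peroxymonosulfate), [K+].[O-]S(=O)(=O)OO
Why: Shi epoxidation of the electron-rich trisubstituted olefin (the vinyl group is left) with the L-fructose-derived ketone should give the (6S)-epoxide under catalyst control, and acid-catalysed 5-exo-tet opening by the tertiary hydroxyl with inversion at C6 then forms the tetrahydrofuran ring with the 2,5-trans relationship (2R from linalool, 5R from the epoxide).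

Step 2
Reactants: 3 (2R,5R)-trans-linalool oxide
Product: 4 methyl (2R,5R)-5-(2-hydroxypropan-2-yl)-2-methyltetrahydrofuran-2-carboxylate
Conditions: O3, NaOH (2.5 M in MeOH), CH2Cl2, −78 °C
Reagents that add atoms: ozone, [O-][O+]=O; methanol, CO
Why: Ozonolysis in methanolic NaOH converts a terminal alkene directly into the methyl ester (the aldehyde hemiacetal is oxidised further by ozone) without touching the quaternary stereocentre.

Step 3
Reactants: 4 hydroxy ester
Product: 5 methyl (2R,5R)-2-methyl-5-(prop-1-en-2-yl)tetrahydrofuran-2-carboxylate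
Conditions: SOCl2, pyridine, CH2Cl2, −20 → 0 °C
Reagents that add atoms: none
Why: Dehydration of the tertiary alcohol through its chlorosulfite (E2 with pyridine) should take one of the six methyl hydrogens rather than the single, inductively deactivated ring methine hydrogen and so give the isopropenyl group, the masked acetyl group of the key step.

Step 4
Reactants: 5 isopropenyl ester; 6 allyl acetate
Product: 7 allyl 3-[(2R,5R)-2-methyl-5-(prop-1-en-2-yl)tetrahydrofuran-2-yl]-3-oxopropanoate (fragment B)
Conditions: LDA (2.2 equiv), 6, THF, −78 °C; then 5, −78 → −20 °C; aq. NH4Cl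
Reagents that add atoms: none
Why: Crossed Claisen condensation of the lithium enolate of allyl acetate with the non-enolisable ester gives the β-keto ester, whose acidic CH2 is the activating handle for the fragment union and whose allyl ester is removable under neutral conditions.

Step 5
Reactants: 1 (R)-linalool
Product: 8 (R)-linalool triethylsilyl ether
Conditions: TESOTf, 2,6-lutidine, CH2Cl2, −78 → 0 °C
Reagents that add atoms: triethylsilyl trifluoromethanesulfonate, CC[Si](CC)(CC)OS(=O)(=O)C(F)(F)F
Why: Silylation of the tertiary allylic alcohol with the triflate blocks the intramolecular oxa-Michael addition that a free hydroxyl would undergo in steps 7 and 8.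

Step 6
Reactants: 8 (R)-linalool triethylsilyl ether
Product: 9 (4R)-4-methyl-4-(triethylsilyloxy)hex-5-enal
Conditions: O3 (1 equiv, indicator dye), pyridine, CH2Cl2, −78 °C; then Me2S
Reagents that add atoms: ozone, [O-][O+]=O
Why: Ozonolysis monitored by an indicator dye cleaves the electron-rich trisubstituted olefin much faster than the monosubstituted vinyl group next to the silyloxy-bearing quaternary carbon, giving the aldehyde.

Step 7
Reactants: 9 aldehyde; 10 (triphenylphosphoranylidene)acetaldehyde
Product: 11 (2E,6R)-6-methyl-6-(triethylsilyloxy)octa-2,7-dienal (fragment A)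
Conditions: toluene, 80 °C
Reagents that add atoms: none
Why: Wittig reaction with the stabilised formylmethylene ylide gives the (E)-enal needed for iminium activation.

Step 8
Reactants: 11 enal (fragment A); 7 β-keto ester (fragment B)
Product: 12 Michael adduct (δ-keto aldehyde carrying the allyl ester)
Conditions: (R)-α,α-diphenylprolinol trimethylsilyl ether (10 mol %), PhCO2H (10 mol %), toluene, rt
Reagents that add atoms: none
Why: Organocatalytic Michael addition: the β-keto ester adds to the (E)-iminium ion on the face not shielded by the diphenyl(silyloxy)methyl group of the (R)-catalyst, which sets the C1 stereocentre under catalyst control while uniting fragments A and B.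

Step 9
Reactants: 12 Michael adduct
Product: 13 δ-keto aldehyde
Conditions: Pd(PPh3)4 (5 mol %), HCO2H, Et3N, THF, rt
Reagents that add atoms: none
Why: Palladium-catalysed deallylation with formate as hydride donor gives the β-keto acid, which decarboxylates at room temperature and so removes the activating group under neutral conditions that leave the aldehyde and the silyl ether intact.

Step 10
Reactants: 13 δ-keto aldehyde
Product: 14 δ-keto acid
Conditions: NaClO2, NaH2PO4, 2-methyl-2-butene, t-BuOH–H2O, 0 °C → rt
Reagents that add atoms: sodium chlorite, [Na+].[O-]Cl=O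
Why: Pinnick oxidation takes the aldehyde to the acid without epimerisation and, with the alkene scavenger, without attack on the vinyl and isopropenyl groups.

Step 11
Reactants: 14 δ-keto acid
Product: 15 hydroxy keto acid
Conditions: HF·pyridine, THF, 0 °C
Reagents that add atoms: none
Why: Fluoride cleaves the tertiary triethylsilyl ether and frees the tertiary allylic alcohol for lactonisation.

Step 12
Reactants: 15 hydroxy keto acid
Product: 16 (4R,7R)-7-methyl-4-{2-[(2R,5R)-2-methyl-5-(prop-1-en-2-yl)tetrahydrofuran-2-yl]-2-oxoethyl}-7-vinyloxepan-2-one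
Conditions: DCC, DMAP (3 equiv), DMAP·HCl, CH2Cl2, 40 °C, slow addition (final 2 mM)
Reagents that add atoms: none
Why: Steglich-type lactonisation: the N-acylpyridinium ion formed from the O-acylisourea and DMAP is reactive enough to acylate a tertiary alcohol, and slow addition favours closure of the seven-membered ring over dimerisation.

Step 13
Reactants: 16 keto lactone
Product: 17 (13S)-hydroxy lactone
Conditions: (R)-2-methyl-CBS-oxazaborolidine (0.3 equiv), catecholborane, toluene, −78 → −40 °C; MeOH, pH 7 buffer
Reagents that add atoms: none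
Why: Corey–Bakshi–Shibata reduction: with the quaternary tetrahydrofuran carbon as the large and the CH2 as the small substituent the (R)-oxazaborolidine should deliver hydride to give the (13S)-alcohol under reagent control, and catecholborane spares the alkenes and the lactone.

Step 14
Reactants: 17 hydroxy lactone
Product: 18 TBS ether of 17
Conditions: TBSOTf, 2,6-lutidine, CH2Cl2, −78 °C
Reagents that add atoms: tert-butyldimethylsilyl trifluoromethanesulfonate, CC(C)(C)[Si](C)(C)OS(=O)(=O)C(F)(F)F
Why: Immediate silylation with the triflate protects the hindered secondary alcohol and prevents its translactonisation onto the ε-lactone carbonyl.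

Step 15
Reactants: 18 TBS ether
Product: 19 keto aldehyde (C5 aldehyde, C8 methyl ketone)
Conditions: O3, NaHCO3, CH2Cl2–MeOH, −78 °C; then Me2S
Reagents that add atoms: ozone, [O-][O+]=O
Why: Exhaustive ozonolysis with reductive work-up unmasks both carbonyl groups of the seco-precursor at once: the vinyl group gives the aldehyde at C5 and the isopropenyl group the methyl ketone at C8.

Step 16
Reactants: 19 keto aldehyde; 20 trimethylsilylacetylene
Product: 21 propargylic alcohol (silylalkyne)
Conditions: Zn(OTf)2 (1.2 equiv), Et3N, toluene, rt
Reagents that add atoms: none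
Why: The zinc acetylide formed in situ from the terminal alkyne, Zn(OTf)2 and Et3N adds to aldehydes but not to ketones, so the two-carbon C6–C7 unit is attached at C5 chemoselectively and without a base strong enough to enolise the methyl ketone.

Step 17
Reactants: 21 propargylic alcohol (silylalkyne)
Product: 22 1-iodoalkyne
Conditions: NIS, AgNO3 (10 mol %), DMF, rt, dark
Reagents that add atoms: N-iodosuccinimide, O=C1CCC(=O)N1I
Why: Silver-catalysed iododesilylation converts the alkynylsilane directly into the 1-iodoalkyne, the precursor of a magnesium acetylide that can be generated without base.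

Step 18
Reactants: 22 1-iodoalkyne
Product: 24 macrocyclic ynediol, via alkynylmagnesium bromide 23 (not isolated)
Conditions: i-PrMgBr (2.1 equiv), THF (2 mM), −78 °C, 10 min; then −78 → −10 °C; aq. NH4Cl
Reagents that add atoms: none
Why: Iodine–magnesium exchange on the 1-iodoalkyne is much faster at −78 °C than addition of i-PrMgBr to a carbonyl group, so (after deprotonation of the C5 hydroxyl by the first equivalent) an alkynylmagnesium bromide forms without any base that could enolise the methyl ketone, and on warming its sp carbon (C7) adds to the acetyl carbonyl carbon (C8) in an intramolecular Grignard 1,2-addition. The closest known reaction types are the chelation-controlled addition of Grignard reagents to α-alkoxy ketones (2-acyltetrahydrofurans) and ring closure by intramolecular addition of metal acetylides to carbonyl groups. The 14-membered carbocycle closes in the 14-exo-trig mode, the carbonyl oxygen staying outside the ring as the new tertiary hydroxyl group. The new C8 stereocentre is controlled by the five-membered chelate of magnesium between the carbonyl oxygen and the tetrahydrofuran oxygen on C9: the acetylide attacks the carbonyl face opposite the ring CH2 (C10), which gives the (8R) carbinol (Cram chelate model). The step needs attack on the ketone and not on the lactone, and ring closure instead of oligomerisation; the chelate activates the ketone, alkynylmagnesium halides are sluggish toward esters at low temperature, the linear C5–C6≡C7 unit cannot reach the neighbouring lactone carbonyl, and the reaction is run at about 2 mM.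

Step 19
Reactants: 24 macrocyclic ynediol
Product: 25 saturated macrocyclic diol
Conditions: H2 (1 atm), Rh/Al2O3 (5 wt % Rh), EtOAc, rt
Reagents that add atoms: none
Why: Heterogeneous hydrogenation saturates the ring alkyne to the C6–C7 CH2CH2 unit; rhodium on alumina is chosen to limit hydrogenolysis of the propargylic C–O bonds.

Step 20
Reactants: 25 saturated macrocyclic diol
Product: 28 α-methylene lactone diol, via Mannich base 26 (not isolated), via trimethylammonium iodide 27 (not isolated)
Conditions: LDA (3.5 equiv), THF, −78 °C; Eschenmoser's salt, −78 → 0 °C; then MeI, MeOH, rt; then aq. NaHCO3, CH2Cl2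
Reagents that add atoms: Eschenmoser's salt (dimethylmethyleneiminium iodide), C=[N+](C)C.[I-]
Why: α-Methylenation of the lactone by enolate aminomethylation with Eschenmoser's salt, exhaustive N-methylation and E1cB elimination; the hydroxyl groups are carried as lithium alkoxides and, with C5 still at the alcohol level, the lactone α-CH2 is the only carbon acid.

Step 21
Reactants: 28 α-methylene lactone diol
Product: 29 C5 ketone
Conditions: Dess–Martin periodinane, NaHCO3, CH2Cl2, 0 °C → rt
Reagents that add atoms: none
Why: Dess–Martin oxidation converts the only secondary alcohol into the C5 ketone and leaves the tertiary alcohol and the α-methylene lactone untouched.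

Step 22
Reactants: 29 C5 ketone
Product: 30 C13 alcohol (deacetyl target)
Conditions: HF·pyridine, pyridine, THF, 0 °C → rt
Reagents that add atoms: none
Why: Buffered HF·pyridine removes the silyl ether without affecting the α-methylene lactone or the tertiary alcohol; the product is acetylated at once to forestall acyl migration from the ε-lactone.

Step 23
Reactants: 30 C13 alcohol
Product: 31 CNP0198878.1 (target)
Conditions: Ac2O, DMAP (cat.), pyridine, CH2Cl2, 0 °C
Reagents that add atoms: acetic anhydride, CC(=O)OC(C)=O
Why: DMAP-catalysed acetylation esterifies the secondary C13 alcohol while the hindered tertiary C8 alcohol does not react, which completes the target.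

**Compound list**

1 | (R)-(−)-linalool, (3R)-3,7-dimethylocta-1,6-dien-3-ol | C=C[C@](C)(O)CCC=C(C)C | starting material
2 | (3R,6S)-6,7-epoxy-3,7-dimethyloct-1-en-3-ol | C=C[C@](C)(O)CC[C@@H]1OC1(C)C | intermediate
3 | (2R,5R)-trans-linalool oxide, 2-[(2R,5R)-5-methyl-5-vinyltetrahydrofuran-2-yl]propan-2-ol | C=C[C@@]1(C)CC[C@@H](O1)C(C)(C)O | intermediate
4 | methyl (2R,5R)-5-(2-hydroxypropan-2-yl)-2-methyltetrahydrofuran-2-carboxylate | COC(=O)[C@@]1(C)CC[C@@H](O1)C(C)(C)O | intermediate
5 | methyl (2R,5R)-2-methyl-5-(prop-1-en-2-yl)tetrahydrofuran-2-carboxylate | COC(=O)[C@@]1(C)CC[C@@H](O1)C(C)=C | intermediate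
6 | allyl acetate | CC(=O)OCC=C | starting material
7 | allyl 3-[(2R,5R)-2-methyl-5-(prop-1-en-2-yl)tetrahydrofuran-2-yl]-3-oxopropanoate | C=CCOC(=O)CC(=O)[C@@]1(C)CC[C@@H](O1)C(C)=C | intermediate
8 | (R)-linalool triethylsilyl ether | C=C[C@](C)(O[Si](CC)(CC)CC)CCC=C(C)C | intermediate
9 | (4R)-4-methyl-4-(triethylsilyloxy)hex-5-enal | C=C[C@](C)(O[Si](CC)(CC)CC)CCC=O | intermediate
10 | (triphenylphosphoranylidene)acetaldehyde | O=CC=P(c1ccccc1)(c1ccccc1)c1ccccc1 | starting material
11 | (2E,6R)-6-methyl-6-(triethylsilyloxy)octa-2,7-dienal | C=C[C@](C)(O[Si](CC)(CC)CC)CC/C=C/C=O | intermediate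
12 | Michael adduct: allyl β-keto ester with the 2-oxoethyl group on the new CH centre (C1), TES ether | C=C[C@](C)(O[Si](CC)(CC)CC)CC[C@@H](CC=O)C(C(=O)OCC=C)C(=O)[C@@]1(C)CC[C@@H](O1)C(C)=C | intermediate
13 | δ-keto aldehyde (TES ether) | C=C[C@](C)(O[Si](CC)(CC)CC)CC[C@@H](CC=O)CC(=O)[C@@]1(C)CC[C@@H](O1)C(C)=C | intermediate
14 | δ-keto acid (TES ether) | C=C[C@](C)(O[Si](CC)(CC)CC)CC[C@@H](CC(=O)O)CC(=O)[C@@]1(C)CC[C@@H](O1)C(C)=C | intermediate
15 | hydroxy keto acid (free tertiary allylic alcohol) | C=C[C@](C)(O)CC[C@@H](CC(=O)O)CC(=O)[C@@]1(C)CC[C@@H](O1)C(C)=C | intermediate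
16 | (4R,7R)-7-methyl-4-{2-[(2R,5R)-2-methyl-5-(prop-1-en-2-yl)tetrahydrofuran-2-yl]-2-oxoethyl}-7-vinyloxepan-2-one | C1C(=O)O[C@@](C)(C=C)CC[C@@H]1CC(=O)[C@@]1(C)CC[C@@H](O1)C(C)=C | intermediate
17 | (13S)-hydroxy lactone (secondary alcohol next to the tetrahydrofuran quaternary carbon) | C1C(=O)O[C@@](C)(C=C)CC[C@@H]1C[C@H](O)[C@@]1(C)CC[C@@H](O1)C(C)=C | intermediate
18 | TBS ether of 17 | C1C(=O)O[C@@](C)(C=C)CC[C@@H]1C[C@H](O[Si](C)(C)C(C)(C)C)[C@@]1(C)CC[C@@H](O1)C(C)=C | intermediate
19 | keto aldehyde: 7-formyl lactone with 5-acetyltetrahydrofuran, TBS ether | C1C(=O)O[C@@](C)(C=O)CC[C@@H]1C[C@H](O[Si](C)(C)C(C)(C)C)[C@@]1(C)CC[C@@H](O1)C(C)=O | intermediate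
20 | trimethylsilylacetylene | C#C[Si](C)(C)C | starting material
21 | propargylic alcohol with trimethylsilylalkyne (C5 epimers) | C1C(=O)O[C@@](C)(C(O)C#C[Si](C)(C)C)CC[C@@H]1C[C@H](O[Si](C)(C)C(C)(C)C)[C@@]1(C)CC[C@@H](O1)C(C)=O | intermediate
22 | 1-iodoalkyne (C5 epimers) | C1C(=O)O[C@@](C)(C(O)C#CI)CC[C@@H]1C[C@H](O[Si](C)(C)C(C)(C)C)[C@@]1(C)CC[C@@H](O1)C(C)=O | intermediate
23 | alkynylmagnesium bromide with bromomagnesium alkoxide | C1C(=O)O[C@@](C)(C(O[Mg]Br)C#C[Mg]Br)CC[C@@H]1C[C@H](O[Si](C)(C)C(C)(C)C)[C@@]1(C)CC[C@@H](O1)C(C)=O | intermediate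
24 | macrocyclic ynediol: 14-membered ring with C6≡C7, (8R) tertiary alcohol, C5 secondary alcohol, TBS ether | C1C(=O)O[C@]2(C)CC[C@@H]1C[C@H](O[Si](C)(C)C(C)(C)C)[C@@]1(C)CC[C@@H](O1)[C@](C)(O)C#CC2O | intermediate
25 | saturated macrocyclic diol | C1C(=O)O[C@]2(C)CC[C@@H]1C[C@H](O[Si](C)(C)C(C)(C)C)[C@@]1(C)CC[C@@H](O1)[C@](C)(O)CCC2O | intermediate
26 | Mannich base: α-(dimethylaminomethyl) lactone | CN(C)CC1C(=O)O[C@]2(C)CC[C@@H]1C[C@H](O[Si](C)(C)C(C)(C)C)[C@@]1(C)CC[C@@H](O1)[C@](C)(O)CCC2O | intermediate
27 | trimethylammonium iodide of 26 | C[N+](C)(C)CC1C(=O)O[C@]2(C)CC[C@@H]1C[C@H](O[Si](C)(C)C(C)(C)C)[C@@]1(C)CC[C@@H](O1)[C@](C)(O)CCC2O.[I-] | intermediate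
28 | α-methylene lactone diol (TBS ether) | C=C1C(=O)O[C@]2(C)CC[C@@H]1C[C@H](O[Si](C)(C)C(C)(C)C)[C@@]1(C)CC[C@@H](O1)[C@](C)(O)CCC2O | intermediate
29 | C5 ketone (TBS ether) | C=C1C(=O)O[C@]2(C)CC[C@@H]1C[C@H](O[Si](C)(C)C(C)(C)C)[C@@]1(C)CC[C@@H](O1)[C@](C)(O)CCC2=O | intermediate
30 | C13 alcohol (deacetyl target) | C=C1C(=O)O[C@]2(C)CC[C@@H]1C[C@H](O)[C@@]1(C)CC[C@@H](O1)[C@](C)(O)CCC2=O | intermediate
31 | CNP0198878.1 | C=C1C(=O)O[C@]2(C)CC[C@@H]1C[C@H](OC(C)=O)[C@@]1(C)CC[C@@H](O1)[C@](C)(O)CCC2=O | target

**Step count**

Total step count: 23. Longest linear sequence: 20 steps (steps 1–4, then 8–23).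

**Steps most likely to fail, with fallbacks**

Step 18 (macrocyclisation). Intermolecular addition (oligomerisation) may outrun the slow closure of the 14-membered ring, or i-PrMgBr may add to, reduce or enolise the methyl ketone before the iodine–magnesium exchange is complete. The fallback sets out from 18 and comes back at 24, closing the ring at the other end of the two-carbon unit. Ozonolysis of 18 stopped after the more electron-rich isopropenyl group has reacted (indicator dye, Me2S) should give the methyl ketone F1 with the vinyl group intact. Ethynylmagnesium bromide (THF, −78 °C) then adds to the acetyl group under the same chelate control, now intermolecularly and with excess reagent, to give the (8R) tertiary propargylic alcohol F2. NIS with catalytic AgNO3 converts the terminal alkyne into the 1-iodoalkyne F3, and ozonolysis of the vinyl group gives the aldehyde F4. A Nozaki–Hiyama–Kishi reaction (CrCl2, catalytic NiCl2, THF, high dilution), which is established for iodoalkyne–aldehyde macrocyclisation and tolerates the free tertiary alcohol, then closes the ring to 24.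

Step 12 (lactonisation on the tertiary alcohol). Acylation of the hindered tertiary allylic alcohol may be too slow, so that dimerisation to the diolide or rearrangement of the activated acid to the N-acylurea takes over. The fallback sets out from 14 and comes back at 16, and does not activate the acid externally at all. The δ-keto acid 14 is dehydrated (Ac2O, NaOAc, 80 °C) to its six-membered enol lactone F5, an isolable internal active ester. HF·pyridine removes the silyl group to give the hydroxy enol lactone F6. Catalytic DBU (or NaH) in THF then lets the tertiary alkoxide attack the enol ester carbonyl; ring-expanding acyl transfer, driven by release of the ketone from its enol, should give 16.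

Step 20 (late α-methylenation). Enolisation of the lactone next to two lithium alkoxides may be incomplete or unselective, and the lactone acyl group may migrate to the neighbouring C5 alkoxide. The fallback sets out from 25 and comes back at 28 and uses no amide base. Carboxylation of the lactone with methyl magnesium carbonate, Mg(OMe)(OCO2Me), in DMF at 120 °C (the hydroxyls carried as magnesium alkoxides) gives, after acidification, the α-carboxy lactone F7. Aqueous formaldehyde and diethylamine with NaOAc in AcOH then effect Mannich reaction, decarboxylation and amine elimination to give 28.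

**Further compounds**

F1 | step 18 | methyl ketone from selective cleavage of the isopropenyl group of 18 (vinyl intact) | C1C(=O)O[C@@](C)(C=C)CC[C@@H]1C[C@H](O[Si](C)(C)C(C)(C)C)[C@@]1(C)CC[C@@H](O1)C(C)=O
F2 | step 18 | (8R) tertiary propargylic alcohol with terminal alkyne | C1C(=O)O[C@@](C)(C=C)CC[C@@H]1C[C@H](O[Si](C)(C)C(C)(C)C)[C@@]1(C)CC[C@@H](O1)[C@](C)(O)C#C
F3 | step 18 | 1-iodoalkyne of F2 | C1C(=O)O[C@@](C)(C=C)CC[C@@H]1C[C@H](O[Si](C)(C)C(C)(C)C)[C@@]1(C)CC[C@@H](O1)[C@](C)(O)C#CI
F4 | step 18 | aldehyde iodoalkyne (vinyl cleaved to the C5 aldehyde) | C1C(=O)O[C@@](C)(C=O)CC[C@@H]1C[C@H](O[Si](C)(C)C(C)(C)C)[C@@]1(C)CC[C@@H](O1)[C@](C)(O)C#CI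
F5 | step 12 | six-membered enol lactone of 14 (TES ether) | C=C[C@](C)(O[Si](CC)(CC)CC)CC[C@H]1CC(=O)OC(=C1)[C@@]1(C)CC[C@@H](O1)C(C)=C
F6 | step 12 | hydroxy enol lactone (free tertiary alcohol) | C=C[C@](C)(O)CC[C@H]1CC(=O)OC(=C1)[C@@]1(C)CC[C@@H](O1)C(C)=C
F7 | step 20 | α-carboxy lactone of 25 | OC(=O)C1C(=O)O[C@]2(C)CC[C@@H]1C[C@H](O[Si](C)(C)C(C)(C)C)[C@@]1(C)CC[C@@H](O1)[C@](C)(O)CCC2O
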